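**Retrosynthetic overview**
- Target = isocupressic acid 15-oleate (normal labdane, 4S,5R,9S,10R, 13E, 9′Z). Last step: oxidation of the C19 carbinol of agathadiol 15-oleate to the acid.
- Key step: the C15–O bond. A tertiary vinyl carbinol (torulosol-type 13,19-diol) and vinyl oleate are joined by 1,3-hydroxyl transposition plus E-selective enzymatic oleoylation, which also sets 13E.
- The diol comes from a bicyclic 3-oxo-19-ester by C3 deoxygenation and reductive release of the C19 carbinol from an 8-phenylmenthyl ester.
- The bicycle comes from an acyclic β-keto ester by oxidative radical bicyclisation: ring A first (C4–C5), then ring B (C10–C9), exocyclic alkene on termination; the ester auxiliary fixes C4, C5, C9, C10.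
- The acyclic precursor comes from dianion alkylation of 8-phenylmenthyl 2-methylacetoacetate with the allylic bromide made from (E)-nerolidol (allylic oxidation, bromination).

Assumption: the π-shielding model for 8-phenylmenthyl esters (aryl ring over the radical face on the cumyl side, ester anti to the ketone oxygen) predicts that the (−)-alcohol gives the natural 4S,5R,9S,10R series; if experiment shows the opposite sense, the (+)-alcohol is used with no other change.

**Route**

Step 1
Reactants: 1 (−)-8-phenylmenthol; 2 methyl 2-methyl-3-oxobutanoate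
Product: 3 (1R,2S,5R)-5-methyl-2-(2-phenylpropan-2-yl)cyclohexyl 2-methyl-3-oxobutanoate (both C2 epimers)
Conditions: 4-(dimethylamino)pyridine (0.3 equiv), toluene, reflux, 4 Å MS in a Soxhlet thimble
Reagents that add atoms: none
Why: DMAP-catalysed transesterification of an enolisable β-keto ester (through the acylketene) works with hindered secondary alcohols and is driven by removal of methanol; the auxiliary stereocentres are untouched.

Step 2
Reactants: 4 (E)-nerolidol (racemic)
Product: 5 (2E,6E)-2,6,10-trimethyldodeca-2,6,11-triene-1,10-diol (12-hydroxynerolidol)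
Conditions: SeO2 (0.3 equiv), t-BuOOH (3 equiv), salicylic acid (0.1 equiv), CH2Cl2, 0 °C to rt
Reagents that add atoms: tert-butyl hydroperoxide, CC(C)(C)OO (terminal oxidant; the oxygen is passed on by the SeO2 catalyst, O=[Se]=O)
Why: Sharpless-type selenium dioxide allylic oxidation (ene reaction, then [2,3]-shift) takes the E-methyl group of the terminal trisubstituted alkene, so the new primary allylic alcohol is E; the vinyl group and the internal alkene react much more slowly.

Step 3
Reactants: 5
Product: 7 (6E,10E)-12-bromo-3,7,11-trimethyldodeca-1,6,10-trien-3-ol, via primary allylic mesylate 6 (not isolated)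
Conditions: MsCl, Et3N, CH2Cl2, −40 °C; then LiBr, THF, 0 °C
Reagents that add atoms: lithium bromide, [Li+].[Br-]; methanesulfonyl chloride, CS(=O)(=O)Cl (its atoms stay only in intermediate 6)
Why: Selective sulfonylation of the primary allylic hydroxyl (the tertiary one is inert at −40 °C) and SN2 displacement by bromide keep the E geometry.

Step 4
Reactants: 3; 7
Product: 8 8-phenylmenthyl (6E,10E)-14-hydroxy-2,6,10,14-tetramethyl-3-oxohexadeca-6,10,15-trienoate (epimers at C2 and C14)
Conditions: 3 (2.2 equiv), NaH then n-BuLi, THF, 0 °C; add 7, −78 to 0 °C; then H2O (excess 3 recovered)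
Reagents that add atoms: none
Why: Weiler dianion alkylation: the terminal carbanion of the β-keto ester dianion displaces the primary allylic bromide by SN2 without touching alkene geometry; one equivalent of dianion is spent on the free tertiary hydroxyl.

Step 5
Reactants: 8
Product: 9 8-phenylmenthyl 13-hydroxy-3-oxolabda-8(17),14-dien-19-oate (normal labdane series; both C13 epimers)
Conditions: Mn(OAc)3·2H2O (2.2 equiv), Cu(OAc)2·H2O (1 equiv), degassed AcOH, 25 °C, 0.05 M
Reagents that add atoms: none
Why: Snider-type oxidative free-radical polyene cyclisation (trivalent manganese, divalent copper): the α-keto ester radical closes ring A 6-endo (C4–C5) and the tertiary C10 radical closes ring B 6-endo (C10–C9) through a chair–chair array of the E,E-diene, which gives the trans ring fusion, the equatorial C9 chain and the axial ester (it sits anti to the ketone oxygen in the radical); the phenyl ring of the auxiliary shields one face of the radical and so fixes the absolute sense at C4, C5, C9 and C10 (about 10:1 expected, minor diastereomer removed by chromatography); the vinyl carbinol is not attacked, and Cu(OAc)2 oxidises the tertiary C8 radical with loss of a C17 hydrogen to the exocyclic alkene.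

Step 6
Reactants: 9
Product: 11 8-phenylmenthyl 13-hydroxylabda-8(17),14-dien-19-oate (both C13 epimers), via tosylhydrazone 10 (not isolated)
Conditions: TsNHNH2, EtOH, 75 °C; then catecholborane, CHCl3, 0 °C; NaOAc·3H2O, 60 °C
Reagents that add atoms: none
Why: Tosylhydrazone formation and Kabalka-type catecholborane reduction (diazene fragmentation with loss of N2) turn the ketone into CH2 under conditions that leave the ester, both alkenes and the tertiary allylic alcohol alone; no stereocentre is touched.

Step 7
Reactants: 11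
Product: 12 labda-8(17),14-diene-13,19-diol (torulosol and its 13-epimer)
Conditions: LiAlH4, THF, reflux; Fieser work-up (auxiliary 1 recovered)
Reagents that add atoms: none
Why: Hydride reduction is the reliable way to cleave the hindered axial 8-phenylmenthyl ester; it releases the neopentyl C19 carbinol and returns the auxiliary without touching a stereocentre.

Step 8
Reactants: 12; 13 vinyl oleate
Product: 15 agathadiol 15-oleate [(13E)-19-hydroxylabda-8(17),13-dien-15-yl (9Z)-octadec-9-enoate], via agathadiol 14 (not isolated)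
Conditions: VO(OSiPh3)3 (5 mol%), immobilised Burkholderia cepacia lipase, 13 (1.5 equiv), 4 Å MS, i-Pr2O, 35 °C
Reagents that add atoms: none
Why: Proposed new method: a dynamic 1,3-transposition coupled to E-selective enzymatic acylation, in which VO(OSiPh3)3 (pentavalent vanadium) takes up the tertiary allylic alkoxide of 12 and, by reversible [3,3]-shift of the allyl vanadate, equilibrates both C13 epimers with the 13E and 13Z primary allylic alcohols (new C15–O bond), while the oleoyl–serine acyl-enzyme formed from 13 acylates only the primary allylic hydroxyl whose cis neighbour on C13 is the small methyl group (the 13E isomer 14); the 13Z alcohol (decalinylethyl arm cis to the carbinol), the tertiary 13-OH and the neopentyl 19-OH do not fit the narrow alcohol cleft and keep re-equilibrating, so the whole pool is drained to the 13E oleate, irreversibly because the vinyl group leaves as acetaldehyde; the closest known reaction types are the oxovanadium/lipase dynamic kinetic resolution of allylic alcohols with 1,3-hydroxyl transposition and the lipase-based kinetic separation of E/Z allylic alcohols, and what has not been shown is the stereoconvergent E-selective version on an acyclic methyl/alkyl vinyl carbinol with a fatty acyl donor.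

Step 9
Reactants: 15
Product: 17 (13E)-15-[(9Z)-octadec-9-enoyloxy]labda-8(17),13-dien-19-oic acid (isocupressic acid 15-oleate), via C19 aldehyde 16 (not isolated)
Conditions: 2-azaadamantane N-oxyl (5 mol%), PhI(OAc)2 (1.2 equiv), CH2Cl2, rt; then t-BuOH/H2O, 2-methyl-2-butene, NaClO2, NaH2PO4, rt
Reagents that add atoms: sodium chlorite, [Na+].[O-]Cl=O
Why: Nitroxyl-catalysed oxidation takes the hindered neopentyl carbinol to the aldehyde and Pinnick (Lindgren) chlorite oxidation in the same flask gives the acid; the alkenes are protected by the 2-methyl-2-butene scavenger, the allylic ester is inert, and the quaternary C4 cannot epimerise.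

**Compound list**

1 | (−)-8-phenylmenthol, (1R,2S,5R)-5-methyl-2-(2-phenylpropan-2-yl)cyclohexan-1-ol | O[C@@H]1C[C@H](C)CC[C@H]1C(C)(C)c1ccccc1 | starting material (auxiliary, recovered in step 7)
2 | methyl 2-methyl-3-oxobutanoate | CC(=O)C(C)C(=O)OC | starting material
3 | (1R,2S,5R)-5-methyl-2-(2-phenylpropan-2-yl)cyclohexyl 2-methyl-3-oxobutanoate (C2 epimers) | CC(=O)C(C)C(=O)O[C@@H]1C[C@H](C)CC[C@H]1C(C)(C)c1ccccc1 | intermediate
4 | (E)-nerolidol, (6E)-3,7,11-trimethyldodeca-1,6,10-trien-3-ol (racemic) | C=CC(C)(O)CC/C=C(\C)CCC=C(C)C | starting material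
5 | (2E,6E)-2,6,10-trimethyldodeca-2,6,11-triene-1,10-diol (racemic at C10) | C=CC(C)(O)CC/C=C(\C)CC/C=C(\C)CO | intermediate
6 | (2E,6E)-10-hydroxy-2,6,10-trimethyldodeca-2,6,11-trien-1-yl methanesulfonate | C=CC(C)(O)CC/C=C(\C)CC/C=C(\C)COS(C)(=O)=O | intermediate (not isolated)
7 | (6E,10E)-12-bromo-3,7,11-trimethyldodeca-1,6,10-trien-3-ol (racemic at C3) | C=CC(C)(O)CC/C=C(\C)CC/C=C(\C)CBr | intermediate
8 | 8-phenylmenthyl (6E,10E)-14-hydroxy-2,6,10,14-tetramethyl-3-oxohexadeca-6,10,15-trienoate (epimers at C2 and C14) | C=CC(C)(O)CC/C=C(\C)CC/C=C(\C)CCC(=O)C(C)C(=O)O[C@@H]1C[C@H](C)CC[C@H]1C(C)(C)c1ccccc1 | intermediate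
9 | 8-phenylmenthyl 13-hydroxy-3-oxolabda-8(17),14-dien-19-oate: trans-decalin, 5α-H, 9α-H, 10β-CH3, 4α-CH3, ester carbon C19 4β (axial), exocyclic C8=C17, both C13 epimers | C=C1CC[C@@H]2[C@](C)(CCC(=O)[C@]2(C)C(=O)O[C@@H]3C[C@H](C)CC[C@H]3C(C)(C)c3ccccc3)[C@H]1CCC(C)(O)C=C | intermediate
10 | 3-(p-toluenesulfonylhydrazone) of 9 | C=C1CC[C@@H]2[C@](C)(CCC(=NNS(=O)(=O)c3ccc(C)cc3)[C@]2(C)C(=O)O[C@@H]3C[C@H](C)CC[C@H]3C(C)(C)c3ccccc3)[C@H]1CCC(C)(O)C=C | intermediate (not isolated)
11 | 8-phenylmenthyl 13-hydroxylabda-8(17),14-dien-19-oate (8-phenylmenthyl cupressate and its 13-epimer) | C=C1CC[C@@H]2[C@](C)(CCC[C@]2(C)C(=O)O[C@@H]3C[C@H](C)CC[C@H]3C(C)(C)c3ccccc3)[C@H]1CCC(C)(O)C=C | intermediate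
12 | labda-8(17),14-diene-13,19-diol (torulosol and its 13-epimer; ring stereocentres as in 9) | C=C1CC[C@@H]2[C@](C)(CCC[C@]2(C)CO)[C@H]1CCC(C)(O)C=C | intermediate
13 | vinyl oleate, ethenyl (9Z)-octadec-9-enoate | C=COC(=O)CCCCCCC/C=C\CCCCCCCC | starting material
14 | agathadiol, (13E)-labda-8(17),13-diene-15,19-diol | C=C1CC[C@@H]2[C@](C)(CCC[C@]2(C)CO)[C@H]1CC/C(C)=C/CO | intermediate (not isolated)
15 | agathadiol 15-oleate, (13E)-19-hydroxylabda-8(17),13-dien-15-yl (9Z)-octadec-9-enoate | C=C1CC[C@@H]2[C@](C)(CCC[C@]2(C)CO)[C@H]1CC/C(C)=C/COC(=O)CCCCCCC/C=C\CCCCCCCC | intermediate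
16 | (13E)-19-oxolabda-8(17),13-dien-15-yl (9Z)-octadec-9-enoate | C=C1CC[C@@H]2[C@](C)(CCC[C@]2(C)C=O)[C@H]1CC/C(C)=C/COC(=O)CCCCCCC/C=C\CCCCCCCC | intermediate (not isolated)
17 | (13E)-15-[(9Z)-octadec-9-enoyloxy]labda-8(17),13-dien-19-oic acid (4S,5R,9S,10R) | C=C1CC[C@@H]2[C@](C)(CCC[C@]2(C)C(=O)O)[C@H]1CC/C(C)=C/COC(=O)CCCCCCC/C=C\CCCCCCCC | target

**Step count and risks**

Total step count: 9 (one-flask sequences counted once). Longest linear sequence: 8 steps (4 to 17, steps 2–9).

Most likely to fail:

1. Step 8 (the proposed new step). The lipase may not tell the 13E from the 13Z primary alcohol well enough, or the vanadate, enzyme and vinyl ester may interfere with one another. The fallback uses known chemistry, sets out from 12 and comes back at 15. Exhaustive acetylation (Ac2O, DMAP, Et3N, 50 °C) gives labda-8(17),14-diene-13,19-diyl diacetate F1. PdCl2(MeCN)2 (5 mol%, divalent palladium) in THF at rt effects the [3,3] acetate shift to (13E)-labda-8(17),13-diene-15,19-diyl diacetate F2, formed with its 13Z isomer in a ratio of about 2–3:1. K2CO3 in MeOH removes both acetates, and chromatography on AgNO3-impregnated silica gives agathadiol 14, here isolated. Acylation of 14 with 13 by Novozym 435 alone, which takes only the C15 hydroxyl, gives 15.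

2. Step 5. Yield, facial selectivity, the exo/endo alkene ratio and the survival of the tertiary allylic alcohol in AcOH are all uncertain. The fallback sets out from 8 and comes back at 9, and replaces the oxidative cyclisation by a neutral group-transfer radical cyclisation. PhSeCl and pyridine in CH2Cl2 at 0 °C give the α-phenylselanyl β-keto ester F3. Sunlamp irradiation in benzene drives the phenylselanyl-transfer bicyclisation (same non-chelated radical, same auxiliary control) to the C8 selenide 8-phenylmenthyl 13-hydroxy-3-oxo-8-(phenylselanyl)labd-14-en-19-oate F4. H2O2 and pyridine then give 9 by selenoxide syn-elimination, and the exocyclic alkene is separated from endocyclic isomers.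

3. Step 6. The ketone sits next to the quaternary C4 carrying a very large ester, so hydrazone formation or its reduction may stall or give the 2-ene. The fallback sets out from 9 and comes back at 11, and uses a radical deoxygenation of the alcohol instead. NaBH4 in MeOH at 0 °C gives 8-phenylmenthyl 3β,13-dihydroxylabda-8(17),14-dien-19-oate F5. 1,1′-Thiocarbonyldiimidazole and DMAP in toluene at 80 °C derivatise only the secondary hydroxyl, giving the 3β-imidazolylthiocarbonate F6. Bu3SnH and AIBN in toluene at 100 °C (Barton–McCombie) give 11.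

**Further compounds**

F1 | step 8 | labda-8(17),14-diene-13,19-diyl diacetate (C13 epimers) | C=C1CC[C@@H]2[C@](C)(CCC[C@]2(C)COC(C)=O)[C@H]1CCC(C)(OC(C)=O)C=C
F2 | step 8 | (13E)-labda-8(17),13-diene-15,19-diyl diacetate | C=C1CC[C@@H]2[C@](C)(CCC[C@]2(C)COC(C)=O)[C@H]1CC/C(C)=C/COC(C)=O
F3 | step 5 | 8-phenylmenthyl (6E,10E)-14-hydroxy-2,6,10,14-tetramethyl-3-oxo-2-(phenylselanyl)hexadeca-6,10,15-trienoate | C=CC(C)(O)CC/C=C(\C)CC/C=C(\C)CCC(=O)C(C)([Se]c1ccccc1)C(=O)O[C@@H]1C[C@H](C)CC[C@H]1C(C)(C)c1ccccc1
F4 | step 5 | 8-phenylmenthyl 13-hydroxy-3-oxo-8-(phenylselanyl)labd-14-en-19-oate (C8 and C13 epimers) | CC1(CC[C@@H]2[C@](C)(CCC(=O)[C@]2(C)C(=O)O[C@@H]3C[C@H](C)CC[C@H]3C(C)(C)c3ccccc3)[C@H]1CCC(C)(O)C=C)[Se]c1ccccc1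
F5 | step 6 | 8-phenylmenthyl 3β,13-dihydroxylabda-8(17),14-dien-19-oate | C=C1CC[C@@H]2[C@](C)(CC[C@H](O)[C@]2(C)C(=O)O[C@@H]3C[C@H](C)CC[C@H]3C(C)(C)c3ccccc3)[C@H]1CCC(C)(O)C=C
F6 | step 6 | 8-phenylmenthyl 13-hydroxy-3β-[(1H-imidazol-1-yl)carbonothioyloxy]labda-8(17),14-dien-19-oate | C=C1CC[C@@H]2[C@](C)(CC[C@H](OC(=S)n3ccnc3)[C@]2(C)C(=O)O[C@@H]3C[C@H](C)CC[C@H]3C(C)(C)c3ccccc3)[C@H]1CCC(C)(O)C=C
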